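**Retrosynthetic overview**
1. The C5 hydroxyl is unmasked last from its peri methyl ether; before that, the 4-hydroxyphenoxy group is put on C2 by addition–elimination of hydroquinone on a 2-methylsulfinylchromone.
2. Ring C is closed from a 2-hydroxyacetophenone and CS2 (C2 from CS2, C3 from the ketone methyl); the ketone comes from a salicylate ester by one-carbon extension at C4.
3. The strategy rests on ring A: oxygen on C5, C7 and C8a alternates around the ring, prenyl sits on C8, hydrogen on C6 and the acyl carbon C4 on C4a. Ring A is cut into a 1,1,3-trioxygenated 2-prenylbutadiene (C8a, C8, C7, C6) and a 3-alkoxy ynoate (C5, C4a with C4), joined by Diels–Alder addition (bonds C5–C6 and C4a–C8a) and aromatisation.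
4. The diene comes from methyl acetoacetate and prenyl bromide, the ynoate from methoxyacetylene and methyl chloroformate. Ring order: ring A (step 7), then ring C (step 9); the aryloxy ring is bought as hydroquinone.

Key step: step 7

Remark: 5, 6 and 7 are drawn as E isomers, but the geometry is lost in diene 8, so an isomer mixture can be used. 3, 4 and sulfoxide 23 are racemic, and none of their stereocentres reaches the target, which has none.

**Step 1**
Reactants: 1 methyl acetoacetate; 2 prenyl bromide
Product: 3 methyl 2-acetyl-5-methylhex-4-enoate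
Conditions: NaH, THF, 0 °C; then 2, 0 → 23 °C (1 in slight excess)
Reagents that add atoms: none
Why: C-alkylation of the sodium enolate of a β-keto ester by an allylic bromide (acetoacetic ester alkylation), with the excess of 1 limiting double alkylation.

**Step 2**
Reactants: 3 methyl 2-acetyl-5-methylhex-4-enoate
Product: 5 methyl (E)-3-methoxy-2-(3-methylbut-2-enyl)but-2-enoate, via dimethyl ketal 4 (not isolated)
Conditions: HC(OMe)3, cat. H2SO4, MeOH, 23 °C; then pyridinium p-toluenesulfonate, toluene, 110 °C with removal of MeOH
Reagents that add atoms: trimethyl orthoformate, COC(OC)OC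
Why: Acid-catalysed ketalisation by the orthoester and loss of methanol towards the ester-conjugated enol ether is the standard entry to β-methoxy crotonates, and the mild acid should leave the trisubstituted alkene untouched.

**Step 3**
Reactants: 5 methyl (E)-3-methoxy-2-(3-methylbut-2-enyl)but-2-enoate
Product: 6 (E)-3-methoxy-2-(3-methylbut-2-enyl)but-2-enoic acid
Conditions: KOH, MeOH/H2O, reflux; then cold 1 M HCl to pH 3, 0 °C, rapid extraction
Reagents that add atoms: potassium hydroxide, [K+].[OH-]
Why: Saponification of a vinylogous carbonate ester, in which the enol ether is stable to base and the short cold acidification should avoid its hydrolysis.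

**Step 4**
Reactants: 6 (E)-3-methoxy-2-(3-methylbut-2-enyl)but-2-enoic acid
Product: 8 3-methoxy-2-(3-methylbut-2-enyl)-1,1-bis(trimethylsilyloxy)buta-1,3-diene, via trimethylsilyl ester 7 (not isolated)
Conditions: HN(SiMe3)2, cat. Me3SiCl, 60 °C, then evaporation; LiN(iPr)2 added to 7 and Me3SiCl, THF, −78 → 23 °C; pentane, filtration under argon
Reagents that add atoms: hexamethyldisilazane, C[Si](C)(C)N[Si](C)(C)C; chlorotrimethylsilane, C[Si](C)(C)Cl
Why: Silyl ester formation, then γ-deprotonation of the β-methoxy enoate and O-silylation (the Brassard-diene preparation applied to a silyl ester) should give a ketene acetal with two identical silyloxy groups and hence no geometric isomers.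

**Step 5**
Reactants: 9 chloroacetaldehyde dimethyl acetal
Product: 11 methoxyacetylene, via sodium methoxyacetylide 10 (not isolated)
Conditions: NaNH2 (3 equiv), liquid NH3, −33 °C; NH3 evaporated; cold sat. aq. NaCl, −70 → 20 °C, distilled into THF at −78 °C
Reagents that add atoms: none
Why: Elimination of HCl and methanol by NaNH2 gives the sodium alkoxyacetylide, and the cold aqueous quench releases the volatile ynol ether (classical alkoxyacetylene preparation).

**Step 6**
Reactants: 11 methoxyacetylene; 12 methyl chloroformate
Product: 14 methyl 3-methoxyprop-2-ynoate, via lithium methoxyacetylide 13 (not isolated)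
Conditions: n-BuLi, THF, −78 °C; then cannulated into 12 (1.5 equiv), THF, −78 → −20 °C; anhydrous work-up, bulb-to-bulb distillation
Reagents that add atoms: none
Why: Deprotonation of the terminal alkyne and C-acylation of the lithium acetylide by a chloroformate, with inverse addition keeping the product away from unreacted acetylide.

**Step 7**
Reactants: 8 3-methoxy-2-(3-methylbut-2-enyl)-1,1-bis(trimethylsilyloxy)buta-1,3-diene; 14 methyl 3-methoxyprop-2-ynoate
Product: 17 methyl 2-hydroxy-4,6-dimethoxy-3-(3-methylbut-2-enyl)benzoate, via cyclohexadiene adduct 15 (not isolated), via aryl silyl ether 16 (not isolated)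
Conditions: 8 (1.5 equiv), toluene, 100 °C, sealed tube, argon; then aq. citric acid, THF, 23 °C
Reagents that add atoms: none
Why: Proposed new method: the CH2 terminus of diene 8 (future C6) should attack the ether-bearing β-carbon of ynoate 14 (future C5), and the resulting allenyl ester enolate should collapse by its α-carbon (future C4a) onto the bis(silyloxy)-substituted carbon (future C8a), an asynchronous (4+2) cycloaddition in which both new bonds lie in the new six-membered ring A of cyclohexa-1,4-diene 15. The closest known reaction type is the Diels–Alder benzannulation of Brassard and Danishefsky dienes with propiolates and acetylenedicarboxylates; what is not established is a 3-alkoxypropiolate, a push–pull alkyne of lowered electrophilicity, as the two-carbon partner, which is why the more nucleophilic bis(silyl) acetal and heating are chosen, and why the methyl ynol ether is used, since it cannot fragment by retro-ene loss of an alkene at that temperature. Adduct 15 is a doubly allylic silyl ketal whose ionisation gives a phloroglucinol-type arenium ion, so 1,4-loss of Me3SiOH to aryl silyl ether 16 should occur spontaneously or on the mild acid work-up, which also frees the phenol. No stereocentre is formed. The selectivity needed is the mutual orientation of the two partners, and it is secured by the matched polarity of the nucleophilic CH2 terminus and the electrophilic β-carbon; the single hydroxyl of 17, flanked by prenyl and ester, is the oxygen that later becomes O1.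

**Step 8**
Reactants: 17 methyl 2-hydroxy-4,6-dimethoxy-3-(3-methylbut-2-enyl)benzoate
Product: 19 1-[2-hydroxy-4,6-dimethoxy-3-(3-methylbut-2-enyl)phenyl]ethanone, via silylmethyl ketone 18 (not isolated)
Conditions: Me3SiCH2Li (4 equiv), THF/pentane, 0 → 23 °C; then MeOH, 23 °C; dilute HCl, 0 °C
Reagents that add atoms: (trimethylsilyl)methyllithium, [Li]C[Si](C)(C)C
Why: Acyl substitution by the silylmethyllithium reagent should stop at the ketone because the α-silyl ketone is deprotonated at once to its enolate, and methanolysis of the C–Si bond then gives the methyl ketone (ester to methyl ketone conversion), the first equivalent being consumed by the phenol.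

**Step 9**
Reactants: 19 1-[2-hydroxy-4,6-dimethoxy-3-(3-methylbut-2-enyl)phenyl]ethanone
Product: 21 4-hydroxy-5,7-dimethoxy-8-(3-methylbut-2-enyl)-2H-chromene-2-thione, via oxodithioic acid 20 (not isolated)
Conditions: KOtBu (3.5 equiv), CS2, THF, 0 → 23 °C; then cold 1 M HCl
Reagents that add atoms: carbon disulfide, S=C=S
Why: Claisen-type thioacylation of the ketone enolate by CS2 and, on acidification, attack of the only phenol on the dithioacid with loss of H2S should close ring C by a 6-exo-trig addition–elimination, the known route from 2-hydroxyacetophenones to 4-hydroxy-2H-chromene-2-thiones.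

**Step 10**
Reactants: 21 4-hydroxy-5,7-dimethoxy-8-(3-methylbut-2-enyl)-2H-chromene-2-thione
Product: 22 5,7-dimethoxy-8-(3-methylbut-2-enyl)-2-(methylsulfanyl)-4H-chromen-4-one
Conditions: MeI, K2CO3, acetone, 23 °C
Reagents that add atoms: iodomethane, CI
Why: S-Alkylation of the soft sulfur terminus of the ambident anion by MeI gives the 2-alkylsulfanylchromone, as is usual for 4-hydroxy-2-thioxochromenes.

**Step 11**
Reactants: 22 5,7-dimethoxy-8-(3-methylbut-2-enyl)-2-(methylsulfanyl)-4H-chromen-4-one
Product: 23 5,7-dimethoxy-2-(methylsulfinyl)-8-(3-methylbut-2-enyl)-4H-chromen-4-one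
Conditions: KHSO5 (1.1 equiv, as 2KHSO5·KHSO4·K2SO4), MeOH/THF/H2O, 0 °C, no acetone
Reagents that add atoms: potassium peroxymonosulfate, [K+].[O-]S(=O)(=O)OO
Why: Oxygen transfer from peroxymonosulfate to sulfur (sulfide to sulfoxide oxidation) is much faster than to an isolated alkene when no ketone catalyst is present, so the prenyl group should survive, and any sulfone formed would react in the same way in step 12.

**Step 12**
Reactants: 23 5,7-dimethoxy-2-(methylsulfinyl)-8-(3-methylbut-2-enyl)-4H-chromen-4-one; 24 hydroquinone
Product: 25 2-(4-hydroxyphenoxy)-5,7-dimethoxy-8-(3-methylbut-2-enyl)-4H-chromen-4-one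
Conditions: 24 (5 equiv), K2CO3, DMF, 23 °C, argon
Reagents that add atoms: none
Why: Addition–elimination (vinylogous acyl substitution) of the phenoxide at C2 with loss of methanesulfenate is the established entry to 2-aryloxychromones, and the excess of 24 suppresses double arylation.

**Step 13**
Reactants: 25 2-(4-hydroxyphenoxy)-5,7-dimethoxy-8-(3-methylbut-2-enyl)-4H-chromen-4-one
Product: 26 7-O-methylepimedonin G
Conditions: MgI2·OEt2 (3 equiv), toluene/THF, 70 °C; then dilute HCl, 0 °C
Reagents that add atoms: none
Why: MgI2 chelates between the C4 carbonyl and the peri C5 methoxy oxygen so that iodide dealkylates only that ether (chelation-controlled demethylation), and the non-protic conditions should leave the prenyl group, the C7 methyl ether and the aryl enol ether alone.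

**Compound list**
1 | methyl acetoacetate | COC(=O)CC(C)=O | starting material
2 | prenyl bromide (1-bromo-3-methylbut-2-ene) | CC(C)=CCBr | starting material
3 | methyl 2-acetyl-5-methylhex-4-enoate (racemic) | COC(=O)C(CC=C(C)C)C(C)=O | intermediate
4 | methyl 2-(1,1-dimethoxyethyl)-5-methylhex-4-enoate (racemic; not isolated) | COC(=O)C(CC=C(C)C)C(C)(OC)OC | intermediate
5 | methyl (E)-3-methoxy-2-(3-methylbut-2-enyl)but-2-enoate | COC(=O)/C(CC=C(C)C)=C(\C)OC | intermediate
6 | (E)-3-methoxy-2-(3-methylbut-2-enyl)but-2-enoic acid | OC(=O)/C(CC=C(C)C)=C(\C)OC | intermediate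
7 | trimethylsilyl (E)-3-methoxy-2-(3-methylbut-2-enyl)but-2-enoate (not isolated) | C[Si](C)(C)OC(=O)/C(CC=C(C)C)=C(\C)OC | intermediate
8 | 3-methoxy-2-(3-methylbut-2-enyl)-1,1-bis(trimethylsilyloxy)buta-1,3-diene | C=C(OC)C(CC=C(C)C)=C(O[Si](C)(C)C)O[Si](C)(C)C | intermediate
9 | chloroacetaldehyde dimethyl acetal | COC(OC)CCl | starting material
10 | sodium methoxyacetylide (not isolated) | [Na+].[C-]#COC | intermediate
11 | methoxyacetylene | C#COC | intermediate
12 | methyl chloroformate | COC(=O)Cl | starting material
13 | lithium methoxyacetylide (not isolated) | [Li+].[C-]#COC | intermediate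
14 | methyl 3-methoxyprop-2-ynoate | COC#CC(=O)OC | intermediate
15 | methyl 2,4-dimethoxy-5-(3-methylbut-2-enyl)-6,6-bis(trimethylsilyloxy)cyclohexa-1,4-diene-1-carboxylate (not isolated) | COC(=O)C1=C(OC)CC(OC)=C(CC=C(C)C)C1(O[Si](C)(C)C)O[Si](C)(C)C | intermediate
16 | methyl 4,6-dimethoxy-3-(3-methylbut-2-enyl)-2-(trimethylsilyloxy)benzoate (not isolated) | COC(=O)c1c(O[Si](C)(C)C)c(CC=C(C)C)c(OC)cc1OC | intermediate
17 | methyl 2-hydroxy-4,6-dimethoxy-3-(3-methylbut-2-enyl)benzoate | COC(=O)c1c(O)c(CC=C(C)C)c(OC)cc1OC | intermediate
18 | 1-[2-hydroxy-4,6-dimethoxy-3-(3-methylbut-2-enyl)phenyl]-2-(trimethylsilyl)ethanone (formed as its lithium enolate; not isolated) | C[Si](C)(C)CC(=O)c1c(O)c(CC=C(C)C)c(OC)cc1OC | intermediate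
19 | 1-[2-hydroxy-4,6-dimethoxy-3-(3-methylbut-2-enyl)phenyl]ethanone | CC(=O)c1c(O)c(CC=C(C)C)c(OC)cc1OC | intermediate
20 | 3-[2-hydroxy-4,6-dimethoxy-3-(3-methylbut-2-enyl)phenyl]-3-oxopropanedithioic acid (not isolated) | SC(=S)CC(=O)c1c(O)c(CC=C(C)C)c(OC)cc1OC | intermediate
21 | 4-hydroxy-5,7-dimethoxy-8-(3-methylbut-2-enyl)-2H-chromene-2-thione | COc1cc(OC)c2c(O)cc(=S)oc2c1CC=C(C)C | intermediate
22 | 5,7-dimethoxy-8-(3-methylbut-2-enyl)-2-(methylsulfanyl)-4H-chromen-4-one | COc1cc(OC)c2c(=O)cc(SC)oc2c1CC=C(C)C | intermediate
23 | 5,7-dimethoxy-2-(methylsulfinyl)-8-(3-methylbut-2-enyl)-4H-chromen-4-one (racemic at sulfur) | COc1cc(OC)c2c(=O)cc(S(C)=O)oc2c1CC=C(C)C | intermediate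
24 | hydroquinone | Oc1ccc(O)cc1 | starting material
25 | 2-(4-hydroxyphenoxy)-5,7-dimethoxy-8-(3-methylbut-2-enyl)-4H-chromen-4-one | COc1cc(OC)c2c(=O)cc(Oc3ccc(O)cc3)oc2c1CC=C(C)C | intermediate
26 | 7-O-methylepimedonin G, 5-hydroxy-2-(4-hydroxyphenoxy)-7-methoxy-8-(3-methylbut-2-enyl)-4H-chromen-4-one | COc1cc(O)c2c(=O)cc(Oc3ccc(O)cc3)oc2c1CC=C(C)C | target

**Step count and risks**
Total steps: 13. Longest linear sequence: 11 steps (steps 1–4 and 7–13); steps 5 and 6 form the side branch to ynoate 14.

Steps most likely to fail:

1. Step 7 (Proposed new method). The donor-substituted ynoate may add too slowly, so that the silyl ketene acetal is lost by hydrolysis, silyl migration or oligomerisation before cycloaddition, or the first C–C bond may form without ring closure. The fallback uses directed ortho-metalation, which is known chemistry. It sets out from prenyl bromide 2 and methyl chloroformate 12 together with purchased 3,5-dimethoxyphenol F1, and it comes back to the route at benzoate 17. The phenol is protected with MOMCl and iPr2NEt in CH2Cl2 to give 1,3-dimethoxy-5-(methoxymethoxy)benzene F2. Lithiation with n-BuLi in THF at 0 °C between the acetal and a methoxy group, transmetalation with CuBr·SMe2 and alkylation by 2 should give 1,5-dimethoxy-3-(methoxymethoxy)-2-(3-methylbut-2-enyl)benzene F3. A second lithiation at the remaining position next to the acetal and quenching with 12 should give methyl 4,6-dimethoxy-2-(methoxymethoxy)-3-(3-methylbut-2-enyl)benzoate F4. Catalytic HCl in MeOH at 23 °C then removes the acetal to give 17.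

2. Step 8. Acyl substitution may be too slow at an ester that is flanked by two ortho substituents and deactivated as its lithium phenoxide, or a second equivalent may add before enolisation and lead to Peterson-type olefination. The fallback sets out from 17 and returns at 19. Condensation of 17 with NaCH2S(O)CH3 (made from NaH and DMSO) in DMSO/THF at 23 °C should give the β-keto sulfoxide 1-[2-hydroxy-4,6-dimethoxy-3-(3-methylbut-2-enyl)phenyl]-2-(methylsulfinyl)ethanone F5. Reductive cleavage of its C–S bond with aluminium amalgam (Al/Hg) in aqueous THF at 0 → 23 °C then gives methyl ketone 19.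

3. Step 13. Lewis-acid activation of the pyranone carbonyl may also labilise the aryl enol ether at C2, so that the aryloxy group is exchanged or lost, or ether cleavage may extend to the C7 methoxy group of the electron-rich final compound. The fallback moves the demethylation ahead of the aryl ether formation; it sets out from 22 and returns at target 26. Treatment of 22 with MgI2·OEt2 as in step 13 should give 5-hydroxy-7-methoxy-8-(3-methylbut-2-enyl)-2-(methylsulfanyl)-4H-chromen-4-one F6. Oxidation with KHSO5 as in step 11 should give 5-hydroxy-7-methoxy-2-(methylsulfinyl)-8-(3-methylbut-2-enyl)-4H-chromen-4-one F7. Displacement with excess hydroquinone 24 and K2CO3 in DMF, where hydroquinone is deprotonated in preference to the chelated C5 hydroxyl, then gives 26 directly.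

**Further compounds**
F1 | step 7 | 3,5-dimethoxyphenol (purchased starting material of the fallback) | COc1cc(O)cc(OC)c1
F2 | step 7 | 1,3-dimethoxy-5-(methoxymethoxy)benzene | COCOc1cc(OC)cc(OC)c1
F3 | step 7 | 1,5-dimethoxy-3-(methoxymethoxy)-2-(3-methylbut-2-enyl)benzene | COCOc1cc(OC)cc(OC)c1CC=C(C)C
F4 | step 7 | methyl 4,6-dimethoxy-2-(methoxymethoxy)-3-(3-methylbut-2-enyl)benzoate | COCOc1c(CC=C(C)C)c(OC)cc(OC)c1C(=O)OC
F5 | step 8 | 1-[2-hydroxy-4,6-dimethoxy-3-(3-methylbut-2-enyl)phenyl]-2-(methylsulfinyl)ethanone | CS(=O)CC(=O)c1c(O)c(CC=C(C)C)c(OC)cc1OC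
F6 | step 13 | 5-hydroxy-7-methoxy-8-(3-methylbut-2-enyl)-2-(methylsulfanyl)-4H-chromen-4-one | COc1cc(O)c2c(=O)cc(SC)oc2c1CC=C(C)C
F7 | step 13 | 5-hydroxy-7-methoxy-2-(methylsulfinyl)-8-(3-methylbut-2-enyl)-4H-chromen-4-one | COc1cc(O)c2c(=O)cc(S(C)=O)oc2c1CC=C(C)C
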